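**Strategy.** Both perhydro-1-benzoxepine halves are folded from one (S,S,S)-diepoxy vinyl ketone. The disconnection is the biomimetic one: the acetoxy-bearing oxepane O1–C2–C3–C4–C5–C6–C7 and its fused cyclohexane arise from a 2,3:6,7-diepoxide whose tertiary carbons C2 and C6 are 1,5-related and whose C7 oxygen becomes the ring oxygen. In one operation a silyl triflate triggers epoxonium formation (O7–C2) and capture at C6 by a regiodefined C10=C11 silyl enol ether, closing this oxepane in the last ring-forming event and setting C6, C7 and C11. The precursor is an acyclic diepoxy enol ether attached by cross-metathesis to the finished right-hand bicycle.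

Key step: step 11

Remark (numbering): chain locants follow the squalene-type C24 backbone. Left oxepane: O, C2(Me2), C3, C4, C5, C6(Me), C7. Left cyclohexane: C6–C11, with C10 the tertiary carbinol carbon. Bridge: C12–C13. Right cyclohexane: C14–C19, with C15 the tertiary carbinol carbon. Right oxepane: C18, C19–C23(Me2), O. In the benzoxepine names, positions 3/5a/6/7/9a are chain C3/C6/C11/C10/C7 (left) and C22/C19/C14/C15/C18 (right).

Assumption: the L-fructose-derived enantiomer of the Shi ketone is taken as an available catalyst and is expected to give the (S)-configured oxiranes, the mirror image of the outcome with the D-fructose-derived ketone.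

Step 1
Reactants: 1 geranyl bromide ((2E)-1-bromo-3,7-dimethylocta-2,6-diene); 2 N-methoxy-N-methylacetamide
Product: 4 (4E)-N-methoxy-N,5,9-trimethyldeca-4,8-dienamide, via lithium enolate 3 (not isolated)
Conditions: LiN(iPr)2, THF, −78 °C; then 1, −78 → −40 °C
Reagents that add atoms: none
Why: SN2 alkylation of the lithium amide enolate with the allylic bromide adds the two carbons that become C9 and C10 (C14 and C15 in the other half); no stereocenter is formed and the E olefin is untouched.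

Step 2
Reactants: 4 (4E)-N-methoxy-N,5,9-trimethyldeca-4,8-dienamide
Product: 5 (S,S,S)-diepoxy Weinreb amide
Conditions: L-fructose-derived Shi ketone (0.3 equiv per olefin), Oxone (2KHSO5·KHSO4·K2SO4), K2CO3, Bu4NHSO4, aq. Na2B4O7 buffer, MeCN/dimethoxymethane, 0 °C
Reagents that add atoms: potassium peroxymonosulfate (oxidant of Oxone), [K+].[O-]S(=O)(=O)OO
Why: Shi asymmetric epoxidation, in which the chiral dioxirane epoxidizes both trisubstituted olefins through the spiro transition state, each under catalyst control, to give the (2S,3S) internal and (2S) terminal oxiranes.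

Step 3
Reactants: 5 (S,S,S)-diepoxy Weinreb amide
Product: 6 (S,S,S)-diepoxy vinyl ketone
Conditions: CH2=CHMgBr, THF, −78 → −20 °C; inverse quench into cold 0.5 M aq. HCl (brief)
Reagents that add atoms: vinylmagnesium bromide, C=C[Mg]Br
Why: Weinreb ketone synthesis, in which the chelated tetrahedral adduct stops at the ketone stage and the trisubstituted oxiranes are inert to the Grignard reagent at low temperature; the acidic quench keeps the liberated amine from adding to the enone.

Step 4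
Reactants: 6 (S,S,S)-diepoxy vinyl ketone
Product: 8 (4Z)-tert-butyldimethylsilyl enol ether of the vinyl adduct, via bromomagnesium enolate 7 (not isolated)
Conditions: CH2=CHMgBr (1.3 equiv), CuBr·SMe2 (10 mol%), TBSCl, HMPA, THF, −78 → −40 °C; Et3N, cold aq. NaHCO3
Reagents that add atoms: vinylmagnesium bromide, C=C[Mg]Br; tert-butyldimethylsilyl chloride, CC(C)(C)[Si](C)(C)Cl
Why: copper-catalysed conjugate addition of the Grignard reagent with O-silylation of the enolate gives the enol ether regiospecifically at C14=C15; addition through the s-cis enone should give the Z isomer needed for the chair in step 5.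

Step 5
Reactants: 8 (4Z)-tert-butyldimethylsilyl enol ether
Product: 9 (3S,5aS,6S,9aS)-3-[(tert-butyldimethylsilyl)oxy]-2,2,5a-trimethyl-6-(prop-2-en-1-yl)octahydro-1-benzoxepin-7(2H)-one
Conditions: TBSOTf (0.5 equiv), 2,6-di-tert-butyl-4-methylpyridine (DTBMP), CH2Cl2, −78 °C; aq. NaHCO3
Reagents that add atoms: none
Why: silyl-triflate-promoted tandem oxa-/carbacyclization of a 1,5-diepoxide terminated by an enol silane, in which the 18,19-oxirane oxygen opens the silylated terminal oxirane at tertiary C23 and C14 of the enol ether opens the epoxonium ion at tertiary C19 with inversion through a chair, so that C22 and C18 keep the Shi configurations, C19 becomes the trans ring-fusion carbon with axial methyl and the allyl-bearing C14 is equatorial (also the thermodynamic α-epimer).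

Step 6
Reactants: 9 bicyclic ketone
Product: 10 tert-butyldimethylsilyl ether of (3S,5aS,6R,9aS)-2,2,5a-trimethyl-7-methylidene-6-(prop-2-en-1-yl)decahydro-1-benzoxepin-3-ol
Conditions: Ph3PCH3Br, KOtBu, toluene, rt → 80 °C
Reagents that add atoms: methyltriphenylphosphonium bromide, C[P+](c1ccccc1)(c1ccccc1)c1ccccc1.[Br-]
Why: Wittig methylenation of the hindered ketone; the α-stereocenter is already the equatorial, thermodynamically preferred one, so base-mediated epimerization is not a concern.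

Step 7
Reactants: 10 exocyclic diene
Product: 11 tert-butyldimethylsilyl ether of (3S,5aS,6S,7S,9aS)-2,2,5a-trimethyl-6-(prop-2-en-1-yl)octahydro-2H-spiro[1-benzoxepine-7,2'-oxiran]-3-ol
Conditions: dimethyldioxirane (1.05 equiv, acetone solution), CH2Cl2, −40 → −20 °C
Reagents that add atoms: dimethyldioxirane, CC1(C)OO1
Why: electrophilic dioxirane epoxidation should select the more electron-rich 1,1-disubstituted olefin over the vinyl group and attack from the equatorial face, because the axial face is shielded by the syn-axial C19 methyl; this sets C15 with the oxygen equatorial.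

Step 8
Reactants: 11 spiro-oxirane
Product: 12 (3S,5aS,6S,7S,9aS)-3-[(tert-butyldimethylsilyl)oxy]-2,2,5a,7-tetramethyl-6-(prop-2-en-1-yl)decahydro-1-benzoxepin-7-ol
Conditions: LiAlH4, THF, 0 °C → rt
Reagents that add atoms: none
Why: hydride opens the spiro-oxirane at its CH2 carbon (SN2 epoxide reduction), turning it into the axial methyl and leaving the equatorial tertiary alcohol with the C15 configuration set in step 7.

Step 9
Reactants: 12 right-hand bicyclic alcohol; 6 (S,S,S)-diepoxy vinyl ketone (2.5 equiv)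
Product: 13 (4E)-enone joining the bicycle and the diepoxide chain
Conditions: Hoveyda–Grubbs second-generation catalyst (5 mol%), CH2Cl2, 40 °C
Reagents that add atoms: none
Why: olefin cross-metathesis between a terminal olefin and an electron-poor vinyl ketone is selective for the cross product and gives the E enone, forming the C11=C12 bond; oxiranes, silyl ether and tertiary alcohol are tolerated.

Step 10
Reactants: 13 (4E)-enone
Product: 14 (3Z)-triethylsilyl enol ether
Conditions: Et3SiH (1.5 equiv), RhCl(PPh3)3 (2 mol%), THF, 50 °C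
Reagents that add atoms: triethylsilane, CC[SiH](CC)CC
Why: rhodium-catalysed 1,4-hydrosilylation of the enone with a monohydrosilane gives the silyl enol ether regiospecifically at C10=C11 (predominantly Z), a regiochemistry that enolization of the saturated ketone could not provide.

Step 11
Reactants: 14 (3Z)-triethylsilyl enol ether
Product: 16 tetracyclic ketone (left C3–OSiEt3 and C10=O; right C15–OSiEt3 and C22–OTBS), via O15-triethylsilyl enol ether 15 (not isolated)
Conditions: TESOTf (2.2 equiv), DTBMP (3 equiv), CH2Cl2, −78 °C; aq. NaHCO3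
Reagents that add atoms: triethylsilyl trifluoromethanesulfonate, CC[Si](CC)(CC)OS(=O)(=O)C(F)(F)F
Why: TESOTf first caps the C15 hydroxyl (15) and then silylates the terminal 2,3-oxirane, whose tertiary carbon C2 is opened with inversion by the oxygen of the 6,7-oxirane to give a bicyclic epoxonium ion; C11 of the Z enol ether opens this ion at tertiary C6 anti to the departing C6–O bond through a chair, and the silyloxycarbenium ion releases Et3Si+ to give the ketone and regenerate silyl triflate. The closest known reaction type is the silyl-triflate-promoted tandem oxa-/carbacyclization of 1,5-diepoxides terminated by enol silanes or allylsilanes (biomimetic epoxide-opening polycyclization), of which step 5 is the model. The oxepane is closed by O7–C2 bond formation in the endo mode at the more substituted oxirane carbon, its seven-membered size being fixed when the C6–O bond of the epoxonium ion breaks, and the cyclohexane by 6-endo opening of the epoxonium ion (C6–C11 bond). C3 and C7 keep the configurations from the Shi epoxidation, C6 is set by inversion of the (6S) carbon of the trans-oxirane, which makes the ring fusion trans with axial methyl, and C11 is set by the Z enol ether in the chair (side chain equatorial), the epimer that equilibration α to the ketone also favours. The step needs endo regioselectivity at both oxiranes and carbon rather than oxygen attack by the terminator: the tertiary carbons C2 and C6 carry the developing positive charge, DTBMP suppresses proton-mediated pathways, and the fully substituted right-hand bicycle is a spectator.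

Step 12
Reactants: 16 tetracyclic ketone
Product: 18 triol (left C3–OH and axial C10–OH; right C15–OH; C22–OTBS), via bis-triethylsilyl carbinol 17 (not isolated)
Conditions: MeMgBr, CeCl3, THF, −78 → 0 °C; AcOH quench, then AcOH/THF/H2O (3:1:1), 40 °C
Reagents that add atoms: methylmagnesium bromide, C[Mg]Br
Why: organocerium-type 1,2-addition to the hindered, enolizable ketone should occur from the equatorial face because the axial face is blocked by the syn-axial C6 methyl, giving the axial tertiary alcohol at C10, after which aqueous acetic acid cleaves the two triethylsilyl ethers (acidic desilylation) while the hindered tert-butyldimethylsilyl ether survives.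

Step 13
Reactants: 18 triol
Product: 19 triacetate tert-butyldimethylsilyl ether
Conditions: Ac2O (excess), DMAP, Et3N, CH2Cl2, 40 °C
Reagents that add atoms: acetic anhydride, CC(=O)OC(C)=O
Why: DMAP-catalysed acylation with excess anhydride esterifies the secondary C3 hydroxyl and both tertiary hydroxyls without touching a stereocenter.

Step 14
Reactants: 19 triacetate tert-butyldimethylsilyl ether
Product: 20 target CNP0169816.1
Conditions: HF·pyridine, THF, 0 °C → rt
Reagents that add atoms: none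
Why: fluoride-mediated silyl ether cleavage (Si–F bond formation) liberates the C22 hydroxyl under conditions that leave the three acetates intact.

**Compound list**

1 | geranyl bromide ((2E)-1-bromo-3,7-dimethylocta-2,6-diene) | CC(C)=CCC/C(C)=C/CBr | starting material
2 | N-methoxy-N-methylacetamide | CC(=O)N(C)OC | starting material
3 | lithium enolate of 2 (lithium 1-[methoxy(methyl)amino]ethenolate) | [Li]OC(=C)N(C)OC | intermediate (not isolated)
4 | (4E)-N-methoxy-N,5,9-trimethyldeca-4,8-dienamide | CC(C)=CCC/C(C)=C/CCC(=O)N(C)OC | intermediate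
5 | 3-[(2S,3S)-3-{2-[(2S)-3,3-dimethyloxiran-2-yl]ethyl}-3-methyloxiran-2-yl]-N-methoxy-N-methylpropanamide | CON(C)C(=O)CC[C@@H]1O[C@@]1(C)CC[C@@H]1OC1(C)C | intermediate
6 | 5-[(2S,3S)-3-{2-[(2S)-3,3-dimethyloxiran-2-yl]ethyl}-3-methyloxiran-2-yl]pent-1-en-3-one | C=CC(=O)CC[C@@H]1O[C@@]1(C)CC[C@@H]1OC1(C)C | intermediate
7 | bromomagnesium (4Z)-7-[(2S,3S)-3-{2-[(2S)-3,3-dimethyloxiran-2-yl]ethyl}-3-methyloxiran-2-yl]hepta-1,4-dien-5-olate | C=CC/C=C(\O[Mg]Br)CC[C@@H]1O[C@@]1(C)CC[C@@H]1OC1(C)C | intermediate (not isolated)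
8 | (4Z)-5-[(tert-butyldimethylsilyl)oxy]-7-[(2S,3S)-3-{2-[(2S)-3,3-dimethyloxiran-2-yl]ethyl}-3-methyloxiran-2-yl]hepta-1,4-diene | C=CC/C=C(\O[Si](C)(C)C(C)(C)C)CC[C@@H]1O[C@@]1(C)CC[C@@H]1OC1(C)C | intermediate
9 | (3S,5aS,6S,9aS)-3-[(tert-butyldimethylsilyl)oxy]-2,2,5a-trimethyl-6-(prop-2-en-1-yl)octahydro-1-benzoxepin-7(2H)-one | C=CC[C@H]1[C@]2(C)CC[C@H](O[Si](C)(C)C(C)(C)C)C(C)(C)O[C@H]2CCC1=O | intermediate
10 | tert-butyldimethylsilyl ether of (3S,5aS,6R,9aS)-2,2,5a-trimethyl-7-methylidene-6-(prop-2-en-1-yl)decahydro-1-benzoxepin-3-ol | C=CC[C@H]1[C@]2(C)CC[C@H](O[Si](C)(C)C(C)(C)C)C(C)(C)O[C@H]2CCC1=C | intermediate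
11 | tert-butyldimethylsilyl ether of (3S,5aS,6S,7S,9aS)-2,2,5a-trimethyl-6-(prop-2-en-1-yl)octahydro-2H-spiro[1-benzoxepine-7,2'-oxiran]-3-ol (oxirane oxygen equatorial) | C=CC[C@H]1[C@]2(C)CC[C@H](O[Si](C)(C)C(C)(C)C)C(C)(C)O[C@H]2CC[C@@]13CO3 | intermediate
12 | (3S,5aS,6S,7S,9aS)-3-[(tert-butyldimethylsilyl)oxy]-2,2,5a,7-tetramethyl-6-(prop-2-en-1-yl)decahydro-1-benzoxepin-7-ol | C=CC[C@H]1[C@]2(C)CC[C@H](O[Si](C)(C)C(C)(C)C)C(C)(C)O[C@H]2CC[C@]1(C)O | intermediate
13 | (4E)-6-[(3S,5aS,6S,7S,9aS)-3-{(tert-butyldimethylsilyl)oxy}-7-hydroxy-2,2,5a,7-tetramethyldecahydro-1-benzoxepin-6-yl]-1-[(2S,3S)-3-{2-[(2S)-3,3-dimethyloxiran-2-yl]ethyl}-3-methyloxiran-2-yl]hex-4-en-3-one | CC1(C)O[C@H]1CC[C@]1(C)O[C@H]1CCC(=O)/C=C/C[C@H]1[C@]2(C)CC[C@H](O[Si](C)(C)C(C)(C)C)C(C)(C)O[C@H]2CC[C@]1(C)O | intermediate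
14 | (3Z)-6-[bicycle as in 13]-1-[bis-oxirane as in 13]-3-[(triethylsilyl)oxy]hex-3-ene | CC1(C)O[C@H]1CC[C@]1(C)O[C@H]1CC/C(O[Si](CC)(CC)CC)=C/CC[C@H]1[C@]2(C)CC[C@H](O[Si](C)(C)C(C)(C)C)C(C)(C)O[C@H]2CC[C@]1(C)O | intermediate
15 | triethylsilyl ether of 14 at the tertiary (benzoxepine C7) hydroxyl | CC1(C)O[C@H]1CC[C@]1(C)O[C@H]1CC/C(O[Si](CC)(CC)CC)=C/CC[C@H]1[C@]2(C)CC[C@H](O[Si](C)(C)C(C)(C)C)C(C)(C)O[C@H]2CC[C@]1(C)O[Si](CC)(CC)CC | intermediate (not isolated)
16 | 1-[(3S,5aS,6S,9aS)-2,2,5a-trimethyl-7-oxo-3-{(triethylsilyl)oxy}decahydro-1-benzoxepin-6-yl]-2-[(3S,5aS,6S,7S,9aS)-3-{(tert-butyldimethylsilyl)oxy}-2,2,5a,7-tetramethyl-7-{(triethylsilyl)oxy}decahydro-1-benzoxepin-6-yl]ethane | CC[Si](CC)(CC)O[C@H]1CC[C@]2(C)[C@H](CCC(=O)[C@H]2CC[C@H]2[C@]3(C)CC[C@H](O[Si](C)(C)C(C)(C)C)C(C)(C)O[C@H]3CC[C@]2(C)O[Si](CC)(CC)CC)OC1(C)C | intermediate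
17 | 1-[(3S,5aS,6S,7R,9aS)-7-hydroxy-2,2,5a,7-tetramethyl-3-{(triethylsilyl)oxy}decahydro-1-benzoxepin-6-yl]-2-[right-hand unit as in 16]ethane | CC[Si](CC)(CC)O[C@H]1CC[C@]2(C)[C@H](CC[C@@](C)(O)[C@H]2CC[C@H]2[C@]3(C)CC[C@H](O[Si](C)(C)C(C)(C)C)C(C)(C)O[C@H]3CC[C@]2(C)O[Si](CC)(CC)CC)OC1(C)C | intermediate (not isolated)
18 | 1-[(3S,5aS,6S,7R,9aS)-3,7-dihydroxy-2,2,5a,7-tetramethyldecahydro-1-benzoxepin-6-yl]-2-[(3S,5aS,6S,7S,9aS)-3-{(tert-butyldimethylsilyl)oxy}-7-hydroxy-2,2,5a,7-tetramethyldecahydro-1-benzoxepin-6-yl]ethane | O[C@H]1CC[C@]2(C)[C@H](CC[C@@](C)(O)[C@H]2CC[C@H]2[C@]3(C)CC[C@H](O[Si](C)(C)C(C)(C)C)C(C)(C)O[C@H]3CC[C@]2(C)O)OC1(C)C | intermediate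
19 | 1-[(3S,5aS,6S,7R,9aS)-3,7-diacetoxy-2,2,5a,7-tetramethyldecahydro-1-benzoxepin-6-yl]-2-[(3S,5aS,6S,7S,9aS)-7-acetoxy-3-{(tert-butyldimethylsilyl)oxy}-2,2,5a,7-tetramethyldecahydro-1-benzoxepin-6-yl]ethane | CC(=O)O[C@H]1CC[C@]2(C)[C@H](CC[C@@](C)(OC(C)=O)[C@H]2CC[C@H]2[C@]3(C)CC[C@H](O[Si](C)(C)C(C)(C)C)C(C)(C)O[C@H]3CC[C@]2(C)OC(C)=O)OC1(C)C | intermediate
20 | CNP0169816.1: 1-[(3S,5aS,6S,7R,9aS)-3,7-diacetoxy-2,2,5a,7-tetramethyldecahydro-1-benzoxepin-6-yl]-2-[(3S,5aS,6S,7S,9aS)-7-acetoxy-3-hydroxy-2,2,5a,7-tetramethyldecahydro-1-benzoxepin-6-yl]ethane | CC(=O)O[C@H]1CC[C@]2(C)[C@H](CC[C@@](C)(OC(C)=O)[C@H]2CC[C@H]2[C@]3(C)CC[C@H](O)C(C)(C)O[C@H]3CC[C@]2(C)OC(C)=O)OC1(C)C | target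

**Totals.** Total step count: 14. Longest linear sequence: 14 steps (1 → 20; enone 6 enters a second time in step 9).

**Steps most likely to fail**

1. Step 11 (key step). The epoxonium ion may not be captured at C6 by the hindered, trisubstituted enol ether. Desilylation of the enol ether, a hydride shift in the activated oxirane, or opening at the secondary oxirane carbon could take over. The fallback sets out from 14 and comes back at 18; it replaces the oxygen-bound silicon terminator by a carbon-bound one. Treatment of 14 with CsF and PhNTf2 (DME, rt) should give the (3Z)-enol triflate F1. Kumada coupling with Me3SiCH2MgCl (Pd(PPh3)4, THF, 0 °C → rt) should give the (3Z)-allylsilane F2. Polycyclization with TMSOTf/DTBMP (CH2Cl2, −78 °C; then K2CO3, aqueous MeOH) should give the tetracyclic exocyclic-olefin diol F3, the left oxepane again being formed in the last ring-forming operation. Ozonolysis (O3, CH2Cl2/MeOH, −78 °C; Me2S) should give the keto diol F4, and MeMgBr/CeCl3 (THF, −78 °C) then leads to triol 18.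

2. Step 5. The same bond construction on the first diepoxide carries the same risks, plus scrambling of silyl groups between the enol ether and the C22 oxygen. The fallback sets out from 8 and comes back at 10. CsF/PhNTf2 should convert 8 into the (4Z)-enol triflate F5, and Me3SiCH2MgCl with Pd(PPh3)4 into the (2Z)-allylsilane F6. TMSOTf/DTBMP cyclization with this terminator delivers the exocyclic olefin directly, as the hydroxy diene F7 after methanolysis of the trimethylsilyl ether. Silylation (TBSOTf, 2,6-lutidine, CH2Cl2, −78 °C) gives 10, so the Wittig step is not needed.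

3. Step 13. Acylation of the axial tertiary C10 hydroxyl, which is syn-axial to the C6 methyl, may stay incomplete, or elimination may set in on forcing. The fallback sets out from 16 and comes back at 19; the C10 oxygen is acylated as its alkoxide at the moment it is formed. MeMgBr/CeCl3 addition to 16 followed by an Ac2O quench (THF, −78 °C → rt) should give the tertiary acetate bis-silyl ether F8. Buffered HF·pyridine (pyridine, THF, 0 °C) should give the diol acetate F9. Ac2O/DMAP/Et3N then has to esterify only a secondary and an equatorial tertiary hydroxyl to reach 19.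

**Further compounds**

F1 | step 11 | (3Z)-6-[(3S,5aS,6S,7S,9aS)-3-{(tert-butyldimethylsilyl)oxy}-7-hydroxy-2,2,5a,7-tetramethyldecahydro-1-benzoxepin-6-yl]-1-[(2S,3S)-3-{2-[(2S)-3,3-dimethyloxiran-2-yl]ethyl}-3-methyloxiran-2-yl]hex-3-en-3-yl trifluoromethanesulfonate | CC1(C)O[C@H]1CC[C@]1(C)O[C@H]1CC/C(OS(=O)(=O)C(F)(F)F)=C/CC[C@H]1[C@]2(C)CC[C@H](O[Si](C)(C)C(C)(C)C)C(C)(C)O[C@H]2CC[C@]1(C)O
F2 | step 11 | (3Z)-allylsilane: F1 with the triflate replaced by CH2SiMe3 | CC1(C)O[C@H]1CC[C@]1(C)O[C@H]1CC/C(C[Si](C)(C)C)=C/CC[C@H]1[C@]2(C)CC[C@H](O[Si](C)(C)C(C)(C)C)C(C)(C)O[C@H]2CC[C@]1(C)O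
F3 | step 11 | 1-[(3S,5aS,6R,9aS)-3-hydroxy-2,2,5a-trimethyl-7-methylidenedecahydro-1-benzoxepin-6-yl]-2-[(3S,5aS,6S,7S,9aS)-3-{(tert-butyldimethylsilyl)oxy}-7-hydroxy-2,2,5a,7-tetramethyldecahydro-1-benzoxepin-6-yl]ethane | O[C@H]1CC[C@]2(C)[C@H](CCC(=C)[C@H]2CC[C@H]2[C@]3(C)CC[C@H](O[Si](C)(C)C(C)(C)C)C(C)(C)O[C@H]3CC[C@]2(C)O)OC1(C)C
F4 | step 11 | 1-[(3S,5aS,6S,9aS)-3-hydroxy-2,2,5a-trimethyl-7-oxodecahydro-1-benzoxepin-6-yl]-2-[right-hand unit as in F3]ethane | O[C@H]1CC[C@]2(C)[C@H](CCC(=O)[C@H]2CC[C@H]2[C@]3(C)CC[C@H](O[Si](C)(C)C(C)(C)C)C(C)(C)O[C@H]3CC[C@]2(C)O)OC1(C)C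
F5 | step 5 | (4Z)-7-[(2S,3S)-3-{2-[(2S)-3,3-dimethyloxiran-2-yl]ethyl}-3-methyloxiran-2-yl]hepta-1,4-dien-5-yl trifluoromethanesulfonate | C=CC/C=C(\OS(=O)(=O)C(F)(F)F)CC[C@@H]1O[C@@]1(C)CC[C@@H]1OC1(C)C
F6 | step 5 | trimethyl[(2Z)-2-{2-[(2S,3S)-3-{2-[(2S)-3,3-dimethyloxiran-2-yl]ethyl}-3-methyloxiran-2-yl]ethyl}hexa-2,5-dien-1-yl]silane | C=CC/C=C(\C[Si](C)(C)C)CC[C@@H]1O[C@@]1(C)CC[C@@H]1OC1(C)C
F7 | step 5 | (3S,5aS,6R,9aS)-2,2,5a-trimethyl-7-methylidene-6-(prop-2-en-1-yl)decahydro-1-benzoxepin-3-ol | C=CC[C@H]1[C@]2(C)CC[C@H](O)C(C)(C)O[C@H]2CCC1=C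
F8 | step 13 | 1-[(3S,5aS,6S,7R,9aS)-7-acetoxy-2,2,5a,7-tetramethyl-3-{(triethylsilyl)oxy}decahydro-1-benzoxepin-6-yl]-2-[right-hand unit as in 16]ethane | CC[Si](CC)(CC)O[C@H]1CC[C@]2(C)[C@H](CC[C@@](C)(OC(C)=O)[C@H]2CC[C@H]2[C@]3(C)CC[C@H](O[Si](C)(C)C(C)(C)C)C(C)(C)O[C@H]3CC[C@]2(C)O[Si](CC)(CC)CC)OC1(C)C
F9 | step 13 | 1-[(3S,5aS,6S,7R,9aS)-7-acetoxy-3-hydroxy-2,2,5a,7-tetramethyldecahydro-1-benzoxepin-6-yl]-2-[(3S,5aS,6S,7S,9aS)-3-{(tert-butyldimethylsilyl)oxy}-7-hydroxy-2,2,5a,7-tetramethyldecahydro-1-benzoxepin-6-yl]ethane | O[C@H]1CC[C@]2(C)[C@H](CC[C@@](C)(OC(C)=O)[C@H]2CC[C@H]2[C@]3(C)CC[C@H](O[Si](C)(C)C(C)(C)C)C(C)(C)O[C@H]3CC[C@]2(C)O)OC1(C)C
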